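**Retrosynthetic overview**
- Cembrane numbering is used. C1 carries the isopropylidene unit (C15 with C16 and C17), C2 is the ketone, C3/C4 the oxirane, C7=C8 the ring alkene, C9 the free carbinol and C12 the acetoxy carbon.
- The strategy rests on one feature of the 14-membered carbocycle. The oxygenated ring carbon C2 is bonded to C1, the ring carbon bearing the exocyclic three-carbon branch. Read as a carbinol next to an isopropenyl-bearing carbon, this is the retron of a [2,3]-Wittig rearrangement.
- Acetate, C9 silyl ether, enone conjugation, C2 oxidation and C2-OH-directed 3,4-epoxidation lead back to a 14-membered propargylic alcohol. Its C3≡C4 alkyne is the precursor of the E-C3=C4(CH3) unit.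
- Cutting C1–C2 gives a 17-membered propargyl allyl ether (C2–O–C16). It is opened at O–C16 to a chloro alcohol, and at C9–C10 to a linalool-derived iodide (C12 bought) and an (E)-enoyl Weinreb amide.
- Rings in forward order: 17-membered oxacycle by Williamson closure, 14-membered carbocycle by ring contraction, oxirane last.

Key step: step 16

Assumption: one antipode of the amide base, to be assigned by a test reaction, leads to the 2R carbinol; no reliable model predicts the sense of induction, and both antipodes of the amine are equally available.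

Step 1
Reactants: 1 (R)-(−)-linalool
Product: 2 (3R)-3,7-dimethyl-3-(triethylsilyloxy)octa-1,6-diene
Conditions: TESOTf, 2,6-lutidine, CH2Cl2, −78 → 0 °C
Reagents that add atoms: triethylsilyl triflate, CC[Si](CC)(CC)OS(=O)(=O)C(F)(F)F
Why: Silyl ether protection with a silyl triflate and a hindered pyridine base silylates even a tertiary allylic alcohol at low temperature without ionising it, so the purchased C12 stereocentre is kept.

Step 2
Reactants: 2 (3R)-3,7-dimethyl-3-(triethylsilyloxy)octa-1,6-diene
Product: 4 (3R)-3,7-dimethyl-3-(triethylsilyloxy)oct-6-en-1-ol, via B-alkyl-9-BBN adduct 3 (not isolated)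
Conditions: 9-BBN, THF, 0 °C → rt; then NaOH, H2O2, 0 °C
Reagents that add atoms: 9-BBN, B1C2CCCC1CCC2 (boron unit, in 3 only); hydrogen peroxide, OO (the hydroxyl oxygen)
Why: In this hydroboration–oxidation the bulky borane adds anti-Markovnikov to the monosubstituted vinyl group far faster than to the trisubstituted alkene, and alkaline peroxide then replaces boron by hydroxyl while the tertiary TES ether holds.

Step 3
Reactants: 4 (3R)-3,7-dimethyl-3-(triethylsilyloxy)oct-6-en-1-ol
Product: 5 (3R)-1-iodo-3,7-dimethyl-3-(triethylsilyloxy)oct-6-ene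
Conditions: I2, PPh3, imidazole, CH2Cl2, 0 °C
Reagents that add atoms: iodine, II
Why: Appel-type iodination converts the primary alcohol into the iodide by SN2 displacement of the alkoxyphosphonium ion under imidazole-buffered conditions that the TES ether tolerates.

Step 4
Reactants: 6 propargyl alcohol
Product: 8 4-methoxybenzyl prop-2-ynyl ether, via sodium prop-2-yn-1-olate 7 (not isolated)
Conditions: NaH (1 equiv), DMF, 0 °C; then PMBCl, 0 °C → rt
Reagents that add atoms: sodium hydride, [Na+].[H-] (sodium, in 7 only); 4-methoxybenzyl chloride, COc1ccc(CCl)cc1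
Why: In this Williamson ether synthesis one equivalent of hydride removes only the O–H proton, which is far more acidic than the alkyne C–H, and the alkoxide is alkylated by the activated benzylic chloride.

Step 5
Reactants: 8 4-methoxybenzyl prop-2-ynyl ether; 9 2-(2-bromoethyl)-1,3-dioxolane
Product: 11 2-[5-(4-methoxybenzyloxy)pent-3-yn-1-yl]-1,3-dioxolane, via lithium acetylide 10 (not isolated)
Conditions: n-BuLi, THF, −78 °C; then 9, DMPU, −78 °C → rt
Reagents that add atoms: n-butyllithium, [Li]CCCC (lithium, in 10 only)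
Why: SN2 alkylation of a lithium acetylide with a primary bromide forms the C4–C5 bond, and the dipolar co-solvent raises the rate of substitution relative to elimination.

Step 6
Reactants: 11 2-[5-(4-methoxybenzyloxy)pent-3-yn-1-yl]-1,3-dioxolane
Product: 12 6-(4-methoxybenzyloxy)hex-4-ynal
Conditions: 1 M HCl, THF, rt
Reagents that add atoms: water, O
Why: Acid-catalysed acetal hydrolysis frees the aldehyde under dilute aqueous acid that leaves the PMB ether and the alkyne alone.

Step 7
Reactants: 12 6-(4-methoxybenzyloxy)hex-4-ynal; 13 ethyl 2-(triphenylphosphoranylidene)propanoate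
Product: 14 ethyl (2E)-8-(4-methoxybenzyloxy)-2-methyloct-2-en-6-ynoate
Conditions: CH2Cl2, rt
Reagents that add atoms: none
Why: Wittig olefination with a stabilised α-methyl ylide should give the (E)-trisubstituted enoate, which fixes the C7=C8 geometry of the target.

Step 8
Reactants: 14 ethyl (2E)-8-(4-methoxybenzyloxy)-2-methyloct-2-en-6-ynoate
Product: 15 (2E)-N-methoxy-8-(4-methoxybenzyloxy)-N,2-dimethyloct-2-en-6-ynamide
Conditions: MeNH(OMe)·HCl, i-PrMgCl, THF, −20 → 0 °C
Reagents that add atoms: N,O-dimethylhydroxylamine hydrochloride, CNOC.Cl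
Why: Weinreb amide formation by aminolysis of the ester with the magnesium amide proceeds at low temperature at the carbonyl group only, because the α-methyl, β-substituted alkene is a poor conjugate acceptor.

Step 9
Reactants: 5 (3R)-1-iodo-3,7-dimethyl-3-(triethylsilyloxy)oct-6-ene; 15 (2E)-N-methoxy-8-(4-methoxybenzyloxy)-N,2-dimethyloct-2-en-6-ynamide
Product: 17 (6E,11R)-1-(4-methoxybenzyloxy)-7,11,15-trimethyl-11-(triethylsilyloxy)hexadeca-6,14-dien-2-yn-8-one, via alkylmagnesium iodide 16 (not isolated)
Conditions: 5 (1.5 equiv), Mg turnings, Et2O, reflux; then 15, THF, −20 → 0 °C; aqueous work-up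
Reagents that add atoms: magnesium, [Mg] (in 16 only)
Why: In the Weinreb ketone synthesis the Grignard reagent adds once to give a chelated adduct that collapses only on work-up, so C9–C10 forms without over-addition; magnesium rather than lithium avoids 1,4 O→C silyl migration, and an excess of the cheap iodide offsets Wurtz coupling.

Step 10
Reactants: 17 (6E,11R)-1-(4-methoxybenzyloxy)-7,11,15-trimethyl-11-(triethylsilyloxy)hexadeca-6,14-dien-2-yn-8-one
Product: 18 (6E,11R,14E)-16-hydroxy-1-(4-methoxybenzyloxy)-7,11,15-trimethyl-11-(triethylsilyloxy)hexadeca-6,14-dien-2-yn-8-one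
Conditions: SeO2 (cat.), t-BuOOH, salicylic acid (cat.), CH2Cl2, 0 °C → rt, stopped before full conversion, 17 recycled
Reagents that add atoms: tert-butyl hydroperoxide, CC(C)(C)OO
Why: Catalytic selenium dioxide allylic oxidation (ene reaction, then [2,3]-shift) attacks the electron-rich prenyl alkene and hydroxylates its E-methyl group (C16), whereas the C7=C8 alkene is deactivated by the ketone and the alkyne reacts much more slowly.

Step 11
Reactants: 18 (6E,11R,14E)-16-hydroxy-1-(4-methoxybenzyloxy)-7,11,15-trimethyl-11-(triethylsilyloxy)hexadeca-6,14-dien-2-yn-8-one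
Product: 20 (6E,11R,14E)-16-chloro-1-(4-methoxybenzyloxy)-7,11,15-trimethyl-11-(triethylsilyloxy)hexadeca-6,14-dien-2-yn-8-one, via allylic mesylate 19 (not isolated)
Conditions: MsCl, 2,4,6-collidine, LiCl, DMF, 0 °C
Reagents that add atoms: methanesulfonyl chloride, CS(=O)(=O)Cl (mesyl group, in 19 only); lithium chloride, [Li+].[Cl-]
Why: In the Collington–Meyers chlorination the mesylate formed in situ is displaced by chloride in an SN2 reaction at the primary carbon, without allylic transposition or loss of the E geometry.

Step 12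
Reactants: 20 (6E,11R,14E)-16-chloro-1-(4-methoxybenzyloxy)-7,11,15-trimethyl-11-(triethylsilyloxy)hexadeca-6,14-dien-2-yn-8-one
Product: 21 (6E,8R,11R,14E)-16-chloro-1-(4-methoxybenzyloxy)-7,11,15-trimethyl-11-(triethylsilyloxy)hexadeca-6,14-dien-2-yn-8-ol
Conditions: (S)-Me-CBS (20 mol %), catecholborane, toluene, −78 °C; MeOH quench
Reagents that add atoms: none
Why: In the Corey–Bakshi–Shibata reduction, with the trisubstituted alkenyl group as the large and C10H2 as the small substituent, the (S)-oxazaborolidine should deliver hydride to the face that gives 9R (cembrane numbering), and catecholborane at −78 °C reduces 1,2 without hydroborating the alkyne or the alkenes.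

Step 13
Reactants: 21 (6E,8R,11R,14E)-16-chloro-1-(4-methoxybenzyloxy)-7,11,15-trimethyl-11-(triethylsilyloxy)hexadeca-6,14-dien-2-yn-8-ol
Product: 22 C9 tert-butyldiphenylsilyl ether of 21
Conditions: TBDPSCl, imidazole, DMAP (cat.), CH2Cl2, rt
Reagents that add atoms: tert-butyldiphenylsilyl chloride, CC(C)(C)[Si](Cl)(c1ccccc1)c1ccccc1
Why: Silyl ether protection with a group that outlasts the later TES cleavage masks the C9 carbinol, and CH2Cl2 in place of DMF keeps N-alkylation of imidazole by the allylic chloride slow.

Step 14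
Reactants: 22 C9 tert-butyldiphenylsilyl ether of 21
Product: 23 (6E,8R,11R,14E)-8-(tert-butyldiphenylsilyloxy)-16-chloro-7,11,15-trimethyl-11-(triethylsilyloxy)hexadeca-6,14-dien-2-yn-1-ol
Conditions: DDQ, CH2Cl2/pH 7 buffer, 0 °C
Reagents that add atoms: none
Why: Oxidative PMB cleavage by DDQ abstracts hydride only from the electron-rich benzylic position, and the buffer protects the tertiary TES ether from the acidic hydroquinone.

Step 15
Reactants: 23 (6E,8R,11R,14E)-8-(tert-butyldiphenylsilyloxy)-16-chloro-7,11,15-trimethyl-11-(triethylsilyloxy)hexadeca-6,14-dien-2-yn-1-ol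
Product: 25 (9R,12R)-17-membered cyclic propargyl allyl ether, via sodium alkoxide 24 (not isolated)
Conditions: NaH, 15-crown-5 (cat.), THF, 45 °C, slow addition of 23 (final ca. 1 mM)
Reagents that add atoms: sodium hydride, [Na+].[H-] (sodium, in 24 only)
Why: Intramolecular Williamson etherification at high dilution lets the primary propargylic alkoxide displace the primary allylic chloride by SN2 at C16, and the linear alkyne and the two E-alkenes reduce the rotors and the transannular strain of the 17-membered ring.

Step 16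
Reactants: 25 (9R,12R)-17-membered cyclic propargyl allyl ether
Product: 27 (1R,2R,9R,12R)-14-membered propargylic alcohol bearing an isopropenyl group at C1, via C2-lithiated ether 26 (not isolated)
Conditions: C2-symmetric bis(1-phenylethyl)amine (the antipode that gives the 2R carbinol), n-BuLi, THF, 0 °C; then 25, −78 → −20 °C
Reagents that add atoms: lithium bis(1-phenylethyl)amide (hand not drawn), [Li]N(C(C)c1ccccc1)C(C)c1ccccc1 (lithium, in 26 only)
Why: The amide removes one of the two diastereotopic protons at C2, the only position activated by both the ether oxygen and the alkyne, and the α-oxy propargyllithium 26 rearranges by a concerted, suprafacial [2,3]-sigmatropic shift through a five-membered envelope in which C2 bonds to C1, the O–C16 bond breaks and the π bond moves to C15=C16. The closest known reaction type is the [2,3]-Wittig ring contraction of macrocyclic allyl propargyl ethers, including its variants with chiral lithium amide bases. The 14-membered carbocycle is closed transannularly by the new C1–C2 bond inside the 17-membered ring, while O, C16 and C15 leave the ring and become the C2 hydroxyl and the isopropenyl group. C2 (R) is controlled by the chiral base, because C9 and C12 are too remote to differentiate the two protons, and C1 (R, anti to the C2 hydroxyl) follows from the E geometry of the C1=C15 alkene in the envelope, a relationship that does not matter in the end since C1 becomes sp2 in step 22. The step needs deprotonation at C2 rather than at C16 or C5, which the higher acidity of the oxygen-flanked propargylic C–H secures, and [2,3] rather than [1,2] migration, which the low temperature secures because the radical-pair pathway has the higher barrier. The two silyl ethers offer the amide no acidic or electrophilic site and stay in place.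

Step 17
Reactants: 27 (1R,2R,9R,12R)-14-membered propargylic alcohol bearing an isopropenyl group at C1
Product: 29 (1R,2R,9R,12R,3Z,7E)-4-iodo allylic alcohol, via cyclic alkenylalanate 28 (not isolated)
Conditions: Red-Al, THF, 0 °C → rt; EtOAc; I2, THF, −78 → 0 °C; Rochelle salt work-up
Reagents that add atoms: Red-Al, [Na+].[AlH2-](OCCOC)OCCOC (sodium, aluminium and alkoxy groups, in 28 only); iodine, II
Why: In the hydroxyl-directed trans-hydroalumination of a propargylic alcohol the O-bound aluminium hydride places H on C3 and Al on C4 within a five-membered ring, and iodinolysis with retention gives the iodide with iodine cis to C2.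

Step 18
Reactants: 29 (1R,2R,9R,12R,3Z,7E)-4-iodo allylic alcohol
Product: 30 (1R,2S,9R,12R,3E,7E)-4-methyl allylic alcohol with the C12 TES ether in place
Conditions: Me2CuLi (from MeLi and CuI, excess), Et2O, 0 °C
Reagents that add atoms: lithium dimethylcuprate, [Li+].C[Cu-]C
Why: Gilman cuprate coupling of an alkenyl iodide proceeds with retention of geometry, so the new C4 methyl ends up cis to C2 and the ring alkene is E, with one extra equivalent of cuprate consumed by the free hydroxyl (the C2 descriptor changes by priority only).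

Step 19
Reactants: 30 (1R,2S,9R,12R,3E,7E)-4-methyl allylic alcohol with the C12 TES ether in place
Product: 31 (1R,2S,9R,12R,3E,7E)-2,12-diol with the C9 TBDPS ether in place
Conditions: HF·pyridine, pyridine, THF, 0 °C
Reagents that add atoms: none
Why: Selective desilylation works because a TES ether is cleaved by buffered HF·pyridine far faster than a TBDPS ether, and the weakly acidic, non-solvolytic medium spares the ionisable C2 allylic alcohol.

Step 20
Reactants: 31 (1R,2S,9R,12R,3E,7E)-2,12-diol with the C9 TBDPS ether in place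
Product: 32 (1R,2R,3S,4S,9R,12R)-3,4-epoxy-2,12-diol
Conditions: VO(acac)2 (cat.), t-BuOOH (anhydrous, in decane), CH2Cl2, 0 °C
Reagents that add atoms: tert-butyl hydroperoxide, CC(C)(C)OO
Why: In the vanadium-catalysed hydroxyl-directed epoxidation the peroxide bound to the C2 vanadate reaches only the allylic C3=C4 alkene, and allylic 1,3-strain between the C4 methyl and C1 keeps C1 away from that methyl, so that the threo epoxy alcohol (3S,4S) should form with the E geometry carried into a trans oxirane.

Step 21
Reactants: 32 (1R,2R,3S,4S,9R,12R)-3,4-epoxy-2,12-diol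
Product: 33 (1R,3R,4S,9R,12R)-3,4-epoxy-2-ketone with the isopropenyl group at C1
Conditions: Dess–Martin periodinane, NaHCO3, CH2Cl2, 0 °C → rt
Reagents that add atoms: none
Why: Dess–Martin oxidation converts the only secondary carbinol into the ketone under buffered, nearly neutral conditions that leave the tertiary C12 alcohol and the oxirane untouched (the C3 descriptor changes by priority only).

Step 22
Reactants: 33 (1R,3R,4S,9R,12R)-3,4-epoxy-2-ketone with the isopropenyl group at C1
Product: 34 (3R,4S,9R,12R)-epoxy enone with the isopropylidene group at C1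
Conditions: DBU, CH2Cl2, rt
Reagents that add atoms: none
Why: Base-catalysed β,γ to α,β isomerisation through the dienolate (the isopulegone-to-pulegone type) moves the double bond into conjugation and erases C1, while the oxirane C3–H is too weakly acidic to epimerise.

Step 23
Reactants: 34 (3R,4S,9R,12R)-epoxy enone with the isopropylidene group at C1
Product: 35 (3R,4S,9R,12R)-C12 acetate with the C9 TBDPS ether in place
Conditions: Ac2O, DMAP, Et3N, CH2Cl2, rt → 40 °C
Reagents that add atoms: acetic anhydride, CC(=O)OC(C)=O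
Why: DMAP-catalysed acylation through the N-acetylpyridinium ion is reactive enough for the tertiary alcohol, the only free hydroxyl, and the hindered cross-conjugated C2 ketone is too poor an electrophile to hold that hydroxyl as a six-membered hemiketal.

Step 24
Reactants: 35 (3R,4S,9R,12R)-C12 acetate with the C9 TBDPS ether in place
Product: 36 CNP0404804.1
Conditions: TBAF, AcOH (1:1), THF, 0 °C → rt
Reagents that add atoms: none
Why: Fluoride-induced desilylation with acetic acid-buffered TBAF is preferred to HF·pyridine, which cleaves TBDPS ethers sluggishly and would endanger the trisubstituted oxirane on long exposure, and the buffer prevents acetate loss or migration.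

**Compound list**
1 | (R)-(−)-linalool, (3R)-3,7-dimethylocta-1,6-dien-3-ol | O[C@](C=C)(C)CCC=C(C)C | starting material
2 | (3R)-3,7-dimethyl-3-(triethylsilyloxy)octa-1,6-diene | CC[Si](CC)(CC)O[C@](C=C)(C)CCC=C(C)C | intermediate
3 | B-alkyl-9-BBN adduct of 2, boron on the former vinyl terminus (C10), C12 unchanged, not isolated | CC[Si](CC)(CC)O[C@](CCB1C2CCCC1CCC2)(C)CCC=C(C)C | intermediate
4 | (3R)-3,7-dimethyl-3-(triethylsilyloxy)oct-6-en-1-ol | CC[Si](CC)(CC)O[C@](CCO)(C)CCC=C(C)C | intermediate
5 | (3R)-1-iodo-3,7-dimethyl-3-(triethylsilyloxy)oct-6-ene (C10–C17 fragment) | CC[Si](CC)(CC)O[C@](CCI)(C)CCC=C(C)C | intermediate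
6 | propargyl alcohol | OCC#C | starting material
7 | sodium prop-2-yn-1-olate, not isolated | [Na+].[O-]CC#C | intermediate
8 | 4-methoxybenzyl prop-2-ynyl ether | C#CCOCc1ccc(OC)cc1 | intermediate
9 | 2-(2-bromoethyl)-1,3-dioxolane | BrCCC1OCCO1 | starting material
10 | lithium acetylide of 8, not isolated | [Li]C#CCOCc1ccc(OC)cc1 | intermediate
11 | 2-[5-(4-methoxybenzyloxy)pent-3-yn-1-yl]-1,3-dioxolane | COc1ccc(COCC#CCCC2OCCO2)cc1 | intermediate
12 | 6-(4-methoxybenzyloxy)hex-4-ynal | O=CCCC#CCOCc1ccc(OC)cc1 | intermediate
13 | ethyl 2-(triphenylphosphoranylidene)propanoate | CCOC(=O)C(C)=P(c1ccccc1)(c1ccccc1)c1ccccc1 | starting material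
14 | ethyl (2E)-8-(4-methoxybenzyloxy)-2-methyloct-2-en-6-ynoate | CCOC(=O)/C(C)=C/CCC#CCOCc1ccc(OC)cc1 | intermediate
15 | (2E)-N-methoxy-8-(4-methoxybenzyloxy)-N,2-dimethyloct-2-en-6-ynamide (C2–C9 fragment) | CON(C)C(=O)/C(C)=C/CCC#CCOCc1ccc(OC)cc1 | intermediate
16 | alkylmagnesium iodide from 5, C12 unchanged, not isolated | CC[Si](CC)(CC)O[C@](CC[Mg]I)(C)CCC=C(C)C | intermediate
17 | (6E,11R)-1-(4-methoxybenzyloxy)-7,11,15-trimethyl-11-(triethylsilyloxy)hexadeca-6,14-dien-2-yn-8-one (acyclic C9 enone) | CC[Si](CC)(CC)O[C@](CCC(=O)/C(C)=C/CCC#CCOCc1ccc(OC)cc1)(C)CCC=C(C)C | intermediate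
18 | (6E,11R,14E)-16-hydroxy derivative of 17 (C16 allylic alcohol) | CC[Si](CC)(CC)O[C@](CCC(=O)/C(C)=C/CCC#CCOCc1ccc(OC)cc1)(C)CC/C=C(\C)CO | intermediate
19 | C16 methanesulfonate of 18, not isolated | CC[Si](CC)(CC)O[C@](CCC(=O)/C(C)=C/CCC#CCOCc1ccc(OC)cc1)(C)CC/C=C(\C)COS(C)(=O)=O | intermediate
20 | (6E,11R,14E)-16-chloro derivative of 17 (C16 allylic chloride) | CC[Si](CC)(CC)O[C@](CCC(=O)/C(C)=C/CCC#CCOCc1ccc(OC)cc1)(C)CC/C=C(\C)CCl | intermediate
21 | (6E,8R,11R,14E)-16-chloro-1-(4-methoxybenzyloxy)-7,11,15-trimethyl-11-(triethylsilyloxy)hexadeca-6,14-dien-2-yn-8-ol (9R,12R in cembrane numbering) | CC[Si](CC)(CC)O[C@](CC[C@@H](O)/C(C)=C/CCC#CCOCc1ccc(OC)cc1)(C)CC/C=C(\C)CCl | intermediate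
22 | C9 tert-butyldiphenylsilyl ether of 21 | CC[Si](CC)(CC)O[C@](CC[C@@H](O[Si](c1ccccc1)(c1ccccc1)C(C)(C)C)/C(C)=C/CCC#CCOCc1ccc(OC)cc1)(C)CC/C=C(\C)CCl | intermediate
23 | (6E,8R,11R,14E)-8-(tert-butyldiphenylsilyloxy)-16-chloro-7,11,15-trimethyl-11-(triethylsilyloxy)hexadeca-6,14-dien-2-yn-1-ol (seco chloro alcohol) | CC[Si](CC)(CC)O[C@](CC[C@@H](O[Si](c1ccccc1)(c1ccccc1)C(C)(C)C)/C(C)=C/CCC#CCO)(C)CC/C=C(\C)CCl | intermediate
24 | sodium alkoxide of 23, not isolated | CC[Si](CC)(CC)O[C@](CC[C@@H](O[Si](c1ccccc1)(c1ccccc1)C(C)(C)C)/C(C)=C/CCC#CC[O-])(C)CC/C=C(\C)CCl.[Na+] | intermediate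
25 | 17-membered ether, ring O–C2H2–C3≡C4–C5–C6–C7=C8(Me)–C9(OTBDPS)–C10–C11–C12(Me)(OTES)–C13–C14–C1H=C15(Me)–C16H2–O; 7E, 1(15)E, 9R, 12R | CC[Si](CC)(CC)O[C@]1(C)CC/C=C(\C)COCC#CCC/C=C(\C)[C@H](O[Si](c2ccccc2)(c2ccccc2)C(C)(C)C)CC1 | intermediate
26 | 25 lithiated at C2, not isolated | CC[Si](CC)(CC)O[C@]1(C)CC/C=C(\C)COC([Li])C#CCC/C=C(\C)[C@H](O[Si](c2ccccc2)(c2ccccc2)C(C)(C)C)CC1 | intermediate
27 | 14-membered carbocycle: C1 isopropenyl, C2 OH, C3≡C4, 7E alkene, C9 OTBDPS, C12 OTES; 1R,2R,9R,12R | CC[Si](CC)(CC)O[C@]1(C)CC[C@H](C(C)=C)[C@@H](O)C#CCC/C=C(\C)[C@H](O[Si](c2ccccc2)(c2ccccc2)C(C)(C)C)CC1 | intermediate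
28 | sodium alkenylalanate, five-membered ring O–Al–C4=C3–C2 fused on the macrocycle, not isolated | CC[Si](CC)(CC)O[C@]1(C)CC[C@H](C(C)=C)[C@H]2O[Al-](OCCOC)(OCCOC)C(=C2)CC/C=C(\C)[C@H](O[Si](c3ccccc3)(c3ccccc3)C(C)(C)C)CC1.[Na+] | intermediate
29 | 4-iodo allylic alcohol, iodine cis to C2 (3Z), 7E; 1R,2R,9R,12R | CC[Si](CC)(CC)O[C@]1(C)CC[C@H](C(C)=C)[C@@H](O)/C=C(\I)CC/C=C(\C)[C@H](O[Si](c2ccccc2)(c2ccccc2)C(C)(C)C)CC1 | intermediate
30 | 4-methyl allylic alcohol, 3E,7E, C12 OTES; 1R,2S,9R,12R | CC[Si](CC)(CC)O[C@]1(C)CC[C@H](C(C)=C)[C@@H](O)/C=C(\C)CC/C=C(\C)[C@H](O[Si](c2ccccc2)(c2ccccc2)C(C)(C)C)CC1 | intermediate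
31 | 2,12-diol, 3E,7E, C9 OTBDPS; 1R,2S,9R,12R | O[C@]1(C)CC[C@H](C(C)=C)[C@@H](O)/C=C(\C)CC/C=C(\C)[C@H](O[Si](c2ccccc2)(c2ccccc2)C(C)(C)C)CC1 | intermediate
32 | 3,4-epoxy-2,12-diol (threo, trans oxirane); 1R,2R,3S,4S,9R,12R | O[C@]1(C)CC[C@H](C(C)=C)[C@@H](O)[C@@H]2O[C@@]2(C)CC/C=C(\C)[C@H](O[Si](c3ccccc3)(c3ccccc3)C(C)(C)C)CC1 | intermediate
33 | 3,4-epoxy-2-ketone with C1 isopropenyl; 1R,3R,4S,9R,12R | O[C@]1(C)CC[C@H](C(C)=C)C(=O)[C@@H]2O[C@@]2(C)CC/C=C(\C)[C@H](O[Si](c3ccccc3)(c3ccccc3)C(C)(C)C)CC1 | intermediate
34 | epoxy enone with C1 isopropylidene, C12 OH free; 3R,4S,9R,12R | O[C@]1(C)CCC(=C(C)C)C(=O)[C@@H]2O[C@@]2(C)CC/C=C(\C)[C@H](O[Si](c3ccccc3)(c3ccccc3)C(C)(C)C)CC1 | intermediate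
35 | C12 acetate of 34; 3R,4S,9R,12R | CC(=O)O[C@]1(C)CCC(=C(C)C)C(=O)[C@@H]2O[C@@]2(C)CC/C=C(\C)[C@H](O[Si](c3ccccc3)(c3ccccc3)C(C)(C)C)CC1 | intermediate
36 | CNP0404804.1; 3R,4S,9R,12R, 7E | CC(=O)O[C@]1(C)CCC(=C(C)C)C(=O)[C@@H]2O[C@@]2(C)CC/C=C(\C)[C@H](O)CC1 | target

**Step count**
Total step count: 24.
Longest linear sequence: 21 steps, from 6 through steps 4–8 and 9–24. The linalool branch (steps 1–3) joins at step 9.

**The three steps most likely to fail**

Step 16 (key step). The chiral amide may discriminate only weakly between the two diastereotopic C2 protons of a large, flexible ring. C2, and with it the later oxirane face, would then be set with low selectivity. Deprotonation by an amide base may also be slow, which would let the [1,2]-shift compete on warming.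
- The fallback separates bond formation from stereocontrol. Setting out from 25, n-BuLi in THF at −78 °C brings about the same contraction without a chiral controller. It should give 27 mixed with the (1S,2S) anti alcohol F1.
- Buffered Dess–Martin oxidation of the mixture gives the C2 ynone F2 as both C1 epimers.
- Reduction with (R)-Me-CBS and catecholborane at −78 °C (branched C1 as the large group, alkynyl as the small group) sets 2R by reagent control.
- The products are 27 and the (1S,2R) alcohol F3, which are separated by chromatography. The route is rejoined at 27 and F3 is held back.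

Step 15. Intermolecular alkylation (oligomer formation) may overtake ring closure. The alkyne may also drift towards the allene under base during the long addition.
- The fallback closes the 17-membered ring at the triple bond instead of at O–C16. Setting out from 22, the allylic chloride is displaced intermolecularly by the sodium alkoxide of but-2-yn-1-ol (cheap, used in excess; NaH, THF/DMF). This gives the but-2-ynyl ether diyne F4.
- Ring-closing alkyne metathesis follows, with a molybdenum benzylidyne tris(triphenylsilanolate) catalyst in dilute toluene. It joins the C4 alkylidyne unit to the ≡C–CH2–O–C16 unit and expels the two caps as one small alkyne. Only these two units are tethered, so no other ring can form, and dilution favours the ring.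
- The route is rejoined at 25, and steps 14 and 15 are not needed.

Step 20. Facial selectivity may be poor if the macrocycle cannot reach the conformer that minimises allylic 1,3-strain. Oxygen may also be delivered in competition to the homoallylic isopropenyl group.
- The fallback makes the oxirane by nucleophilic rather than electrophilic oxygen transfer, under reagent control. Setting out from 31, MnO2 oxidises the allylic C2 carbinol to the isopropenyl dienone F5. DBU then moves the isopropenyl double bond into conjugation to give the cross-conjugated dienone F6.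
- A Weitz–Scheffer-type epoxidation follows, with cumene hydroperoxide and a lanthanum–BINOL–triphenylarsine oxide catalyst. The ligand antipode is chosen for the 3R,4S face.
- The epoxidation should attack only the trisubstituted C3=C4 arm, because the tetrasubstituted C1=C15 arm is hindered and twisted out of conjugation. β,β-Disubstitution is expected to slow the addition.
- The route is rejoined at 34, and on this path the C2 configuration from step 16 no longer matters.

**Further compounds**
F1 | step 16 | (1S,2S,9R,12R) diastereomer of 27 | CC[Si](CC)(CC)O[C@]1(C)CC[C@@H](C(C)=C)[C@H](O)C#CCC/C=C(\C)[C@H](O[Si](c2ccccc2)(c2ccccc2)C(C)(C)C)CC1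
F2 | step 16 | C2 ynone from 27 and F1, both C1 epimers, 9R,12R | CC[Si](CC)(CC)O[C@]1(C)CCC(C(C)=C)C(=O)C#CCC/C=C(\C)[C@H](O[Si](c2ccccc2)(c2ccccc2)C(C)(C)C)CC1
F3 | step 16 | (1S,2R,9R,12R) C1 epimer of 27 | CC[Si](CC)(CC)O[C@]1(C)CC[C@@H](C(C)=C)[C@@H](O)C#CCC/C=C(\C)[C@H](O[Si](c2ccccc2)(c2ccccc2)C(C)(C)C)CC1
F4 | step 15 | seco diyne, 22 with C16–Cl replaced by C16–O–CH2C≡CCH3 | CC[Si](CC)(CC)O[C@](CC[C@@H](O[Si](c1ccccc1)(c1ccccc1)C(C)(C)C)/C(C)=C/CCC#CCOCc1ccc(OC)cc1)(C)CC/C=C(\C)COCC#CC
F5 | step 20 | (1R,9R,12R,3E,7E)-2-ketone with C1 isopropenyl (3-en-2-one) | O[C@]1(C)CC[C@H](C(C)=C)C(=O)/C=C(\C)CC/C=C(\C)[C@H](O[Si](c2ccccc2)(c2ccccc2)C(C)(C)C)CC1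
F6 | step 20 | (9R,12R,3E,7E) cross-conjugated dienone with C1 isopropylidene | O[C@]1(C)CCC(=C(C)C)C(=O)/C=C(\C)CC/C=C(\C)[C@H](O[Si](c2ccccc2)(c2ccccc2)C(C)(C)C)CC1
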